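**Retrosynthetic overview**

1. Target 12 comes from hydrogenolysis of benzyl ether 11, which comes from oxidation (with retention) of the secondary boronic ester 10.
2. Feature the plan rests on: the benzylic CH2 (C1) and the carbinol CH (C2) of the heptadecyl chain are a two-carbon unit between the 1,3,5-trisubstituted benzene ring and the unbranched C15 chain. This is the footprint of a vinyl group that has taken an aryl group on its terminal carbon and an alkyl group plus boron (later oxygen) on its inner carbon.
3. Key disconnection: the aryl–C1 and C2–C3 bonds are made in one operation from aryl triflate 6, vinyllithium 8 and pentadecylboronic ester 3.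
4. 3 comes from 1-pentadecene by hydroboration, 6 from 5-methoxyresorcinol by monobenzylation and triflation, and 8 from tetravinyltin.
5. No ring is formed at any stage: the benzene ring is bought, and the single stereocentre (C2, R) is set in the key step.

Key step: step 5

Assumption: the (Rp,Rp) enantiomer of the MandyPhos-type ligand is taken to give the (R)-boronate, by analogy with simple n-alkyl migrating groups and aryl triflates. The sense of induction is to be checked on alcohol 11 (Mosher esters or chiral HPLC); if it is opposite, the commercially available antipodal ligand is used with no other change.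

Remark: boronate 10, alcohol 11 and target 12 all carry the (R) descriptor. Oxidation proceeds with retention, and replacing B by O does not change the sense of the CIP sequence at this centre.

**Route**

Step 1
Reactants: 1 1-pentadecene; 2 pinacolborane
Product: 3 2-pentadecyl-4,4,5,5-tetramethyl-1,3,2-dioxaborolane
Conditions: [Ir(cod)Cl]2 (1.5 mol%), dppm (3 mol%), HBpin (1.2 equiv), CH2Cl2, rt
Reagents that add atoms: none
Why: Iridium-catalysed anti-Markovnikov hydroboration of a terminal alkene with pinacolborane places boron on the terminal carbon, so the unbranched C15 pinacol boronate should form cleanly.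

Step 2
Reactants: 4 5-methoxyresorcinol
Product: 5 3-(benzyloxy)-5-methoxyphenol
Conditions: BnBr (0.9 equiv), K2CO3 (1.1 equiv), acetone, reflux; chromatography, recovered 4 recycled
Reagents that add atoms: benzyl bromide, BrCc1ccccc1
Why: Williamson ether synthesis with a slight deficit of benzyl bromide on the symmetric diphenol should give the mono-ether as the main product, separable from recovered diol and the bis-ether.

Step 3
Reactants: 5 3-(benzyloxy)-5-methoxyphenol
Product: 6 3-(benzyloxy)-5-methoxyphenyl trifluoromethanesulfonate
Conditions: Tf2O (1.2 equiv), pyridine (2 equiv), CH2Cl2, 0 °C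
Reagents that add atoms: trifluoromethanesulfonic anhydride, O=S(=O)(OS(=O)(=O)C(F)(F)F)C(F)(F)F
Why: O-Sulfonylation of the phenol with triflic anhydride and pyridine is a standard triflation, and the benzyl and methyl ethers are inert to it.

Step 4
Reactants: 7 tetravinyltin
Product: 8 vinyllithium (halide-free, kept as a titrated stock solution in THF)
Conditions: n-BuLi (hexanes), pentane, rt; precipitate filtered under argon, washed with pentane, dissolved in THF, titrated
Reagents that add atoms: n-butyllithium, [Li]CCCC
Why: Tin–lithium exchange (transmetallation) is driven by precipitation of vinyllithium from the hydrocarbon medium and introduces no halide, which matters because halide ions inhibit the palladium catalyst of step 5.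

Step 5
Reactants: 3 2-pentadecyl-4,4,5,5-tetramethyl-1,3,2-dioxaborolane; 8 vinyllithium; 6 3-(benzyloxy)-5-methoxyphenyl trifluoromethanesulfonate
Product: 10 2-[(2R)-1-(3-(benzyloxy)-5-methoxyphenyl)heptadecan-2-yl]-4,4,5,5-tetramethyl-1,3,2-dioxaborolane, via lithium pentadecyl(vinyl)(pinacolato)borate 9 (not isolated)
Conditions: 3 (1.2 equiv), 8 (1.2 equiv), THF, 0 °C to rt, 30 min; then 6 (1.0 equiv), Pd(OAc)2 (2 mol%), (Rp,Rp)-MandyPhos-type ferrocenyl bisphosphine (2.4 mol%), THF, 60 °C, 14–20 h
Reagents that add atoms: none
Why: Vinyllithium adds to the boron of 3 to give the four-coordinate boronate 9, while oxidative addition of triflate 6 to the Pd(0)–bisphosphine complex gives a cationic arylpalladium(II) species that binds the vinyl group of 9. This triggers a 1,2-metallate shift in which the pentadecyl group moves from boron to the boron-bearing carbon anti to palladium as the terminal carbon bonds to palladium, and reductive elimination then joins the aryl group to that terminal carbon, so the aryl–C1 and C2–C3 bonds form and no ring closes. The closest known reaction type is the palladium-catalysed enantioselective conjunctive cross-coupling of vinylboron ate complexes with aryl triflates, which is established for primary alkyl migrating groups. The one new stereocentre (C2, R) is controlled by the chiral ferrocenyl bisphosphine, which decides the alkene face that palladium occupies, the alkyl group arriving on the opposite face. Regioselectivity is inherent because migration can only end on the carbon attached to boron; the chemoselectivity needed, metallate shift rather than direct Suzuki-type transmetallation or β-hydride elimination, is secured by the weakly coordinating triflate counter-ion, the halide-free medium and the wide-bite-angle ligand, which speeds reductive elimination.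

Step 6
Reactants: 10 2-[(2R)-1-(3-(benzyloxy)-5-methoxyphenyl)heptadecan-2-yl]-4,4,5,5-tetramethyl-1,3,2-dioxaborolane
Product: 11 (2R)-1-[3-(benzyloxy)-5-methoxyphenyl]heptadecan-2-ol
Conditions: 30% H2O2, 3 M aq. NaOH, THF, 0 °C to rt
Reagents that add atoms: hydrogen peroxide, OO
Why: Oxidation of the C–B bond by hydroperoxide goes through a 1,2-shift of carbon from boron to oxygen with retention of configuration, so the (R)-boronate should give the (R)-alcohol while the aryl ethers are unaffected.

Step 7
Reactants: 11 (2R)-1-[3-(benzyloxy)-5-methoxyphenyl]heptadecan-2-ol
Product: 12 3-[(2R)-2-hydroxyheptadecyl]-5-methoxyphenol (CNP0573802.1)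
Conditions: H2 (1 atm), 10% Pd/C, EtOAc–EtOH, rt
Reagents that add atoms: none
Why: Catalytic hydrogenolysis cleaves the benzylic C–O bond of the aryl benzyl ether, whereas the homobenzylic secondary alcohol, the methyl ether and the stereocentre have no bond prone to cleavage under these conditions.

**Compound list**

1 | 1-pentadecene | CCCCCCCCCCCCCC=C | starting material
2 | pinacolborane (4,4,5,5-tetramethyl-1,3,2-dioxaborolane) | CC1(C)OBOC1(C)C | starting material
3 | 2-pentadecyl-4,4,5,5-tetramethyl-1,3,2-dioxaborolane | CCCCCCCCCCCCCCCB1OC(C)(C)C(C)(C)O1 | intermediate
4 | 5-methoxyresorcinol (5-methoxybenzene-1,3-diol) | COc1cc(O)cc(O)c1 | starting material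
5 | 3-(benzyloxy)-5-methoxyphenol | COc1cc(O)cc(OCc2ccccc2)c1 | intermediate
6 | 3-(benzyloxy)-5-methoxyphenyl trifluoromethanesulfonate | COc1cc(OCc2ccccc2)cc(OS(=O)(=O)C(F)(F)F)c1 | intermediate
7 | tetravinyltin | C=C[Sn](C=C)(C=C)C=C | starting material
8 | vinyllithium | [Li]C=C | intermediate
9 | lithium pentadecyl(vinyl)(pinacolato)borate (ate complex) | [Li+].C=C[B-]1(CCCCCCCCCCCCCCC)OC(C)(C)C(C)(C)O1 | intermediate
10 | 2-[(2R)-1-(3-(benzyloxy)-5-methoxyphenyl)heptadecan-2-yl]-4,4,5,5-tetramethyl-1,3,2-dioxaborolane | CCCCCCCCCCCCCCC[C@@H](B1OC(C)(C)C(C)(C)O1)Cc1cc(OCc2ccccc2)cc(OC)c1 | intermediate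
11 | (2R)-1-[3-(benzyloxy)-5-methoxyphenyl]heptadecan-2-ol | CCCCCCCCCCCCCCC[C@@H](O)Cc1cc(OCc2ccccc2)cc(OC)c1 | intermediate
12 | 3-[(2R)-2-hydroxyheptadecyl]-5-methoxyphenol | CCCCCCCCCCCCCCC[C@@H](O)Cc1cc(O)cc(OC)c1 | target

**Step count**

Total steps: 7. Longest linear sequence: 5 steps (steps 2, 3, 5, 6, 7, from 5-methoxyresorcinol).

**Steps most likely to fail, with fallbacks**

1. Step 5 (key step). What may go wrong: direct Suzuki-type transfer of the vinyl or alkyl group instead of the metallate shift, β-hydride elimination from the alkylpalladium intermediate, catalyst inhibition by traces of halide or stannane, or insufficient facial selectivity with the long primary alkyl migrating group.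
Fallback, from 6 back to the route at 11: triflate 6 undergoes Stille allylation (allyltributyltin, Pd(PPh3)4, LiCl, dioxane, reflux) to give 1-allyl-3-(benzyloxy)-5-methoxybenzene F1. Epoxidation (mCPBA, NaHCO3, CH2Cl2, 0 °C) should give racemic 2-[3-(benzyloxy)-5-methoxybenzyl]oxirane F2. Jacobsen hydrolytic kinetic resolution (0.55 equiv water, the (salen)Co(III)OAc enantiomer that leaves the (S)-epoxide) should then give (S)-2-[3-(benzyloxy)-5-methoxybenzyl]oxirane F3. Copper-catalysed opening at the terminal carbon with tetradecylmagnesium bromide (CuI 10 mol%, THF, −30 °C) leads to 11 with the stereocentre untouched. The descriptor changes from S to R only because the ranking of the two CH2 substituents swaps. The fallback bypasses 10 and the route continues with step 7.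

2. Step 4. What may go wrong: incomplete tin–lithium exchange, carry-over of butyl(vinyl)stannanes, or loss of titre while handling the pyrophoric solid, so that the ate complex is formed off-stoichiometry or residual organolithium attacks the triflate.
Fallback, from 3 back to the route at 10: boronate 3 is treated with commercial vinylmagnesium bromide in THF in the presence of sodium triflate, which promotes ate-complex formation and scavenges halide, to give bromomagnesium pentadecyl(vinyl)(pinacolato)borate F4. This is coupled with 6 under the same Pd/MandyPhos catalysis (THF, DMSO co-solvent if needed, 60 °C) to give 10. The organotin-derived reagent is avoided altogether.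

3. Step 2. What may go wrong: poor mono-selectivity, with over-alkylation to the bis-ether and some C-benzylation of the very electron-rich ring, leaving little mono-ether after separation.
Fallback, from 4 back to the route at 5: exhaustive benzylation of 4 (BnBr 2.5 equiv, K2CO3, DMF, 60 °C) gives 1,3-bis(benzyloxy)-5-methoxybenzene F5. Nucleophilic mono-debenzylation with sodium ethanethiolate (1.2 equiv, DMF, 100–120 °C, acidic work-up) should then give 5. The attack should go at the benzylic carbon rather than at methyl, and it should stop after one cleavage because the phenoxide formed makes the remaining aryloxy group a much poorer leaving group.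

**Further compounds**

F1 | step 5 | 1-allyl-3-(benzyloxy)-5-methoxybenzene | C=CCc1cc(OCc2ccccc2)cc(OC)c1
F2 | step 5 | rac-2-[3-(benzyloxy)-5-methoxybenzyl]oxirane | COc1cc(CC2CO2)cc(OCc3ccccc3)c1
F3 | step 5 | (S)-2-[3-(benzyloxy)-5-methoxybenzyl]oxirane | COc1cc(C[C@H]2CO2)cc(OCc3ccccc3)c1
F4 | step 4 | bromomagnesium pentadecyl(vinyl)(pinacolato)borate | [Mg+2].[Br-].C=C[B-]1(CCCCCCCCCCCCCCC)OC(C)(C)C(C)(C)O1
F5 | step 2 | 1,3-bis(benzyloxy)-5-methoxybenzene | COc1cc(OCc2ccccc2)cc(OCc2ccccc2)c1
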